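**Retrosynthetic overview**
1. Target 29 ⇐ desilylation of 28 ⇐ angeloylation of the bicyclic hydroxy lactone 25.
2. 25 ⇐ 23: the cyclohexene is closed last by a zinc-mediated intramolecular allylation in which the β-carbon of the lactone (allylzinc from the 3-(bromomethyl)butenolide, a homoenolate equivalent) attacks the enal carbon and sets two stereocentres.
3. 23 ⇐ 16 + acrylate 17: the γ-lactone is made first by enantioselective iridium-catalysed 2-(methoxycarbonyl)allylation of a primary alcohol, then acetal hydrolysis and bromination/elimination.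
4. 16 ⇐ 6: the (Z)-tetrasubstituted alkene comes from alkoxide-directed anti-vinylmagnesiation of a homopropargylic alcohol with C-formylation (as acetal); the vinyl and prenyl termini are degraded to the two CH2OH groups.
5. 6 ⇐ (R)-citronellal (side-chain stereocentre) + oxirane. Ring order: γ-lactone (step 6), then cyclohexene (step 9).

Assumption: (S)-TMBTP is taken as the ligand antipode that gives the (5R) lactone 20; if the sense of induction is the reverse, (R)-TMBTP is used. TBS = tert-butyldimethylsilyl; ring locants are those of the 1-benzofuran-2-one core.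

**Step 1**
Reactants: 1 (3R)-3,7-dimethyloct-6-enal
Product: 3 (3R)-3,7-dimethyloct-6-en-1-yne, via enol nonaflate 2 (not isolated)
Conditions: C4F9SO2F, P2-Et phosphazene base, DMF, −30 → 20 °C
Reagents that add atoms: none
Why: Base-mediated O-sulfonylation of the aldehyde enolate and E2 elimination of the enol nonaflate (one-pot aldehyde-to-alkyne dehydration) give the terminal alkyne, and the stereocentre is not a reacting carbon.

**Step 2**
Reactants: 3 (3R)-3,7-dimethyloct-6-en-1-yne; 4 oxirane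
Product: 6 (5R)-5,9-dimethyldec-8-en-3-yn-1-ol, via lithium acetylide 5 (not isolated)
Conditions: n-BuLi, THF, −78 °C; then 4, BF3·OEt2, −78 °C
Reagents that add atoms: none
Why: Lewis-acid-assisted opening of oxirane by the lithium acetylide (Yamaguchi alkynylation of an epoxide) adds the hydroxyethyl arm without creating a stereocentre.

**Step 3**
Reactants: 6 (5R)-5,9-dimethyldec-8-en-3-yn-1-ol; 7 vinylmagnesium chloride; 8 diethyl phenyl orthoformate
Product: 11 (3E,5R)-4-(diethoxymethyl)-3-ethenyl-5,9-dimethyldeca-3,8-dien-1-yl acetate, via alkenylmagnesium chelate 9 (not isolated), via magnesium alkoxide acetal 10 (not isolated)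
Conditions: 7 (3.2 equiv), CuI (10 mol %), THF, 0 → 45 °C; then 8, 0 °C → rt; then Ac2O, 0 °C
Reagents that add atoms: acetic anhydride CC(=O)OC(C)=O
Why: Proposed new method: the chloromagnesium alkoxide directs an anti-carbomagnesiation in which vinyl adds to the unhindered proximal alkyne carbon while magnesium is held on the distal carbon in a six-membered chelate, so the C–Mg bond, replaced with retention by the orthoformate (Bodroux–Chichibabin acetal synthesis), lies cis to the CH2CH2O arm and fixes the tetrasubstituted alkene geometry before the alkoxide is capped with Ac2O; the closest known reaction is the Duboudin–Fallis anti-carbomagnesiation of propargylic alcohols through a five-membered chelate.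

**Step 4**
Reactants: 11 (3E,5R)-4-(diethoxymethyl)-3-ethenyl-5,9-dimethyldeca-3,8-dien-1-yl acetate
Product: 14 (3E,5R)-4-(diethoxymethyl)-8-hydroxy-3-(hydroxymethyl)-5-methyloct-3-en-1-yl acetate, via tetraol 12 (not isolated), via dialdehyde 13 (not isolated)
Conditions: OsO4 (2 mol %), NMO, acetone/H2O, rt; NaIO4, NaHCO3, THF/H2O, 0 °C; NaBH4, CeCl3·7H2O, MeOH, −20 °C
Reagents that add atoms: N-methylmorpholine N-oxide C[N+]1([O-])CCOCC1; water O
Why: Upjohn dihydroxylation attacks only the vinyl and trisubstituted alkenes (the tetrasubstituted alkene is inert to OsO4), Malaprade cleavage removes one and three carbons, and Luche-type reduction gives the two primary alcohols without touching a stereocentre.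

**Step 5**
Reactants: 14 (3E,5R)-4-(diethoxymethyl)-8-hydroxy-3-(hydroxymethyl)-5-methyloct-3-en-1-yl acetate
Product: 16 (3E,5R)-8-(TBSO)-3-(TBSOCH2)-4-(diethoxymethyl)-5-methyloct-3-en-1-ol, via bis-silyl acetate 15 (not isolated)
Conditions: TBSCl, imidazole, DMF, rt; then K2CO3, MeOH, rt
Reagents that add atoms: tert-butyldimethylsilyl chloride CC(C)(C)[Si](C)(C)Cl
Why: Silylation of both primary alcohols followed by base-catalysed methanolysis of the acetate (transesterification), which spares silyl ethers and the acetal, frees only the homoallylic alcohol.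

**Step 6**
Reactants: 16 (3E,5R)-8-(TBSO)-3-(TBSOCH2)-4-(diethoxymethyl)-5-methyloct-3-en-1-ol; 17 methyl 2-(acetoxymethyl)acrylate
Product: 20 (5R)-5-[(2E,4R)-7-(TBSO)-2-(TBSOCH2)-3-(diethoxymethyl)-4-methylhept-2-en-1-yl]-3-methylideneoxolan-2-one, via aldehyde 18 (not isolated), via hydroxy ester 19 (not isolated)
Conditions: [Ir(cod)Cl]2 (2.5 mol %), (S)-TMBTP (5 mol %), 4-chloro-3-nitrobenzoic acid (10 mol %), Cs2CO3 (20 mol %), THF, 70 °C
Reagents that add atoms: none
Why: Krische transfer-hydrogenative 2-(alkoxycarbonyl)allylation, in which the cyclometallated iridium π-allyl complex dehydrogenates the alcohol and delivers its nucleophilic allyl ligand to the Si face of the transient aldehyde under ligand control, followed by lactonisation, sets the (5R) lactone carbinol centre.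

**Step 7**
Reactants: 20 (5R)-5-[(2E,4R)-7-(TBSO)-2-(TBSOCH2)-3-(diethoxymethyl)-4-methylhept-2-en-1-yl]-3-methylideneoxolan-2-one
Product: 21 (2E)-2-[(2R)-5-(TBSO)pentan-2-yl]-3-(TBSOCH2)-4-[(2R)-4-methylidene-5-oxooxolan-2-yl]but-2-enal
Conditions: oxalic acid (cat.), wet SiO2, CH2Cl2, rt
Reagents that add atoms: water O
Why: Mild acetal hydrolysis through the allyl-stabilised oxocarbenium ion releases the conjugated aldehyde without lactol formation, because the neighbouring oxygen is already locked in the lactone, and leaves alkene geometry and stereocentres unchanged.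

**Step 8**
Reactants: 21 (2E)-2-[(2R)-5-(TBSO)pentan-2-yl]-3-(TBSOCH2)-4-[(2R)-4-methylidene-5-oxooxolan-2-yl]but-2-enal
Product: 23 (2E)-4-[(2R)-4-(bromomethyl)-5-oxo-2,5-dihydrofuran-2-yl]-2-[(2R)-5-(TBSO)pentan-2-yl]-3-(TBSOCH2)but-2-enal, via dibromide 22 (not isolated)
Conditions: Br2, CH2Cl2, −40 → 0 °C; then Et3N, 0 °C
Reagents that add atoms: bromine BrBr
Why: Bromine adds to the exocyclic methylene (the tetrasubstituted alkene is deactivated by the formyl group) and E2 loss of HBr towards the ring gives the 3-(bromomethyl)butenolide by bromination–dehydrobromination with allylic transposition, short contact with the amine at 0 °C protecting the lactone carbinol centre from epimerisation.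

**Step 9**
Reactants: 23 (2E)-4-[(2R)-4-(bromomethyl)-5-oxo-2,5-dihydrofuran-2-yl]-2-[(2R)-5-(TBSO)pentan-2-yl]-3-(TBSOCH2)but-2-enal
Product: 25 (3aS,4S,7aR)-4-hydroxy-3-methylidene-5-[(2R)-5-(TBSO)pentan-2-yl]-6-(TBSOCH2)-3a,4,7,7a-tetrahydro-1-benzofuran-2(3H)-one, via allylzinc bromide 24 (not isolated)
Conditions: Zn dust, THF/sat. aq NH4Cl, 0 °C → rt, 0.01 M
Reagents that add atoms: none
Why: Proposed new method: zinc insertion gives an allylzinc that is a homoenolate equivalent of the lactone, and its γ-carbon (the lactone β-carbon) adds to the tethered aldehyde in a chair Zimmerman–Traxler transition state (intramolecular Barbier allylation) where the short tether enforces cis ring fusion to the existing lactone centre and equatorial placement of both the ring substituent and the aldehyde substituent gives the anti carbinol, setting C-3a and C-4 and regenerating the exocyclic methylene; the closest known reactions are intermolecular zinc-mediated additions of 3-(bromomethyl)furan-2(5H)-ones to aldehydes.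

**Step 10**
Reactants: 25 (3aS,4S,7aR)-4-hydroxy-3-methylidene-5-[(2R)-5-(TBSO)pentan-2-yl]-6-(TBSOCH2)-3a,4,7,7a-tetrahydro-1-benzofuran-2(3H)-one; 26 (2Z)-2-methylbut-2-enoic acid
Product: 28 (3aR,4S,7aR)-3-methylidene-2-oxo-5-[(2R)-5-(TBSO)pentan-2-yl]-6-(TBSOCH2)-2,3,3a,4,7,7a-hexahydro-1-benzofuran-4-yl (2Z)-2-methylbut-2-enoate, via mixed anhydride 27 (not isolated)
Conditions: 26, 2,4,6-trichlorobenzoyl chloride, Et3N, toluene, rt; then 25, 75 °C
Reagents that add atoms: none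
Why: Yamaguchi-type mixed-anhydride esterification without a nucleophilic catalyst acylates the hindered secondary alcohol with retention at carbon and keeps the (Z) geometry of the angelate.

**Step 11**
Reactants: 28 (3aR,4S,7aR)-3-methylidene-2-oxo-5-[(2R)-5-(TBSO)pentan-2-yl]-6-(TBSOCH2)-2,3,3a,4,7,7a-hexahydro-1-benzofuran-4-yl (2Z)-2-methylbut-2-enoate
Product: 29 (3aR,4S,7aR)-6-(hydroxymethyl)-5-[(2R)-5-hydroxypentan-2-yl]-3-methylidene-2-oxo-2,3,3a,4,7,7a-hexahydro-1-benzofuran-4-yl (2Z)-2-methylbut-2-enoate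
Conditions: HF·pyridine, pyridine/THF, 0 °C → rt
Reagents that add atoms: none
Why: Fluoride-mediated desilylation cleaves both primary silyl ethers and leaves the ester, the α-methylene lactone and all stereocentres untouched.

**Compound list**
1 | (3R)-3,7-dimethyloct-6-enal, (R)-citronellal | O=CC[C@H](C)CCC=C(C)C | starting material
2 | (3R)-3,7-dimethylocta-1,6-dien-1-yl nonafluorobutane-1-sulfonate (E/Z mixture) | C[C@H](CCC=C(C)C)C=COS(=O)(=O)C(F)(F)C(F)(F)C(F)(F)C(F)(F)F | intermediate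
3 | (3R)-3,7-dimethyloct-6-en-1-yne | C#C[C@H](C)CCC=C(C)C | intermediate
4 | oxirane | C1CO1 | starting material
5 | lithium (3R)-3,7-dimethyloct-6-en-1-yn-1-ide | [Li]C#C[C@H](C)CCC=C(C)C | intermediate
6 | (5R)-5,9-dimethyldec-8-en-3-yn-1-ol | OCCC#C[C@H](C)CCC=C(C)C | intermediate
7 | vinylmagnesium chloride | C=C[Mg]Cl | starting material
8 | diethyl phenyl orthoformate | CCOC(OCC)Oc1ccccc1 | starting material
9 | alkenylmagnesium chelate (C-magnesiated chloromagnesium alkoxide of (5R)-3-ethenyl-5,9-dimethyldeca-3,8-dien-1-ol) | C=C/C(CCO[Mg]Cl)=C(/[Mg]Cl)[C@H](C)CCC=C(C)C | intermediate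
10 | chloromagnesium alkoxide of (3E,5R)-4-(diethoxymethyl)-3-ethenyl-5,9-dimethyldeca-3,8-dien-1-ol | C=C/C(CCO[Mg]Cl)=C(/C(OCC)OCC)[C@H](C)CCC=C(C)C | intermediate
11 | (3E,5R)-4-(diethoxymethyl)-3-ethenyl-5,9-dimethyldeca-3,8-dien-1-yl acetate | C=C/C(CCOC(C)=O)=C(/C(OCC)OCC)[C@H](C)CCC=C(C)C | intermediate
12 | tetraol from double dihydroxylation of 11 (new carbinol centres as mixtures) | OCC(O)/C(CCOC(C)=O)=C(/C(OCC)OCC)[C@H](C)CCC(O)C(C)(C)O | intermediate
13 | (3E,5R)-4-(diethoxymethyl)-3-formyl-5-methyl-8-oxooct-3-en-1-yl acetate | O=C/C(CCOC(C)=O)=C(/C(OCC)OCC)[C@H](C)CCC=O | intermediate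
14 | (3E,5R)-4-(diethoxymethyl)-8-hydroxy-3-(hydroxymethyl)-5-methyloct-3-en-1-yl acetate | OC/C(CCOC(C)=O)=C(/C(OCC)OCC)[C@H](C)CCCO | intermediate
15 | (3E,5R)-8-(TBSO)-3-(TBSOCH2)-4-(diethoxymethyl)-5-methyloct-3-en-1-yl acetate | CC(C)(C)[Si](C)(C)OC/C(CCOC(C)=O)=C(/C(OCC)OCC)[C@H](C)CCCO[Si](C)(C)C(C)(C)C | intermediate
16 | (3E,5R)-8-(TBSO)-3-(TBSOCH2)-4-(diethoxymethyl)-5-methyloct-3-en-1-ol | CC(C)(C)[Si](C)(C)OC/C(CCO)=C(/C(OCC)OCC)[C@H](C)CCCO[Si](C)(C)C(C)(C)C | intermediate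
17 | methyl 2-(acetoxymethyl)acrylate | C=C(COC(C)=O)C(=O)OC | starting material
18 | (3E,5R)-8-(TBSO)-3-(TBSOCH2)-4-(diethoxymethyl)-5-methyloct-3-enal | CC(C)(C)[Si](C)(C)OC/C(CC=O)=C(/C(OCC)OCC)[C@H](C)CCCO[Si](C)(C)C(C)(C)C | intermediate
19 | methyl (4R,6E,8R)-11-(TBSO)-6-(TBSOCH2)-7-(diethoxymethyl)-4-hydroxy-8-methyl-2-methylideneundec-6-enoate | CC(C)(C)[Si](C)(C)OC/C(C[C@@H](O)CC(=C)C(=O)OC)=C(/C(OCC)OCC)[C@H](C)CCCO[Si](C)(C)C(C)(C)C | intermediate
20 | (5R)-5-[(2E,4R)-7-(TBSO)-2-(TBSOCH2)-3-(diethoxymethyl)-4-methylhept-2-en-1-yl]-3-methylideneoxolan-2-one | CC(C)(C)[Si](C)(C)OC/C(C[C@@H]1CC(=C)C(=O)O1)=C(/C(OCC)OCC)[C@H](C)CCCO[Si](C)(C)C(C)(C)C | intermediate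
21 | (2E)-2-[(2R)-5-(TBSO)pentan-2-yl]-3-(TBSOCH2)-4-[(2R)-4-methylidene-5-oxooxolan-2-yl]but-2-enal | CC(C)(C)[Si](C)(C)OC/C(C[C@@H]1CC(=C)C(=O)O1)=C(/C=O)[C@H](C)CCCO[Si](C)(C)C(C)(C)C | intermediate
22 | (2E)-4-[(2R)-4-bromo-4-(bromomethyl)-5-oxooxolan-2-yl]-2-[(2R)-5-(TBSO)pentan-2-yl]-3-(TBSOCH2)but-2-enal (C-4 epimers) | CC(C)(C)[Si](C)(C)OC/C(C[C@@H]1CC(Br)(CBr)C(=O)O1)=C(/C=O)[C@H](C)CCCO[Si](C)(C)C(C)(C)C | intermediate
23 | (2E)-4-[(2R)-4-(bromomethyl)-5-oxo-2,5-dihydrofuran-2-yl]-2-[(2R)-5-(TBSO)pentan-2-yl]-3-(TBSOCH2)but-2-enal | CC(C)(C)[Si](C)(C)OC/C(C[C@@H]1C=C(CBr)C(=O)O1)=C(/C=O)[C@H](C)CCCO[Si](C)(C)C(C)(C)C | intermediate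
24 | allylzinc bromide derived from 23 | CC(C)(C)[Si](C)(C)OC/C(C[C@@H]1C=C(C[Zn]Br)C(=O)O1)=C(/C=O)[C@H](C)CCCO[Si](C)(C)C(C)(C)C | intermediate
25 | (3aS,4S,7aR)-4-hydroxy-3-methylidene-5-[(2R)-5-(TBSO)pentan-2-yl]-6-(TBSOCH2)-3a,4,7,7a-tetrahydro-1-benzofuran-2(3H)-one | C=C1C(=O)O[C@@H]2CC(CO[Si](C)(C)C(C)(C)C)=C([C@H](C)CCCO[Si](C)(C)C(C)(C)C)[C@@H](O)[C@H]12 | intermediate
26 | (2Z)-2-methylbut-2-enoic acid, angelic acid | C/C=C(/C)C(=O)O | starting material
27 | (2Z)-2-methylbut-2-enoic 2,4,6-trichlorobenzoic anhydride | C/C=C(/C)C(=O)OC(=O)c1c(Cl)cc(Cl)cc1Cl | intermediate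
28 | (3aR,4S,7aR)-3-methylidene-2-oxo-5-[(2R)-5-(TBSO)pentan-2-yl]-6-(TBSOCH2)-2,3,3a,4,7,7a-hexahydro-1-benzofuran-4-yl (2Z)-2-methylbut-2-enoate | C=C1C(=O)O[C@@H]2CC(CO[Si](C)(C)C(C)(C)C)=C([C@H](C)CCCO[Si](C)(C)C(C)(C)C)[C@@H](OC(=O)/C(C)=C\C)[C@H]12 | intermediate
29 | (3aR,4S,7aR)-6-(hydroxymethyl)-5-[(2R)-5-hydroxypentan-2-yl]-3-methylidene-2-oxo-2,3,3a,4,7,7a-hexahydro-1-benzofuran-4-yl (2Z)-2-methylbut-2-enoate | C=C1C(=O)O[C@@H]2CC(CO)=C([C@H](C)CCCO)[C@@H](OC(=O)/C(C)=C\C)[C@H]12 | target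

**Totals**
Total step count: 11. Longest linear sequence: 11 (from 1).

**Steps most likely to fail, with fallbacks**

Step 3. The homopropargylic alkoxide may direct poorly, or vinyl may add to the other alkyne carbon. The fallback sets out from 3 and comes back at 11, using the established propargylic version followed by a one-carbon homologation. Alkyne 3 is hydroxymethylated (n-BuLi, paraformaldehyde) to (4R)-4,8-dimethylnon-7-en-2-yn-1-ol F1. Anti-vinylmagnesiation through the five-membered chelate and trapping with 8 gives (2Z,4R)-3-(diethoxymethyl)-2-ethenyl-4,8-dimethylnona-2,7-dien-1-ol F2. CBr4/PPh3 converts it into (3Z,5R)-3-(bromomethyl)-4-(diethoxymethyl)-5,9-dimethyldeca-1,3,8-triene F3. CuI-catalysed coupling with (isopropoxydimethylsilyl)methylmagnesium chloride gives [(3E,5R)-4-(diethoxymethyl)-3-ethenyl-5,9-dimethyldeca-3,8-dien-1-yl](isopropoxy)dimethylsilane F4. Tamao oxidation (H2O2, KF, KHCO3) gives (3E,5R)-4-(diethoxymethyl)-3-ethenyl-5,9-dimethyldeca-3,8-dien-1-ol F5, and acetylation returns 11.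

Step 6. The transient β,γ-unsaturated aldehyde may isomerise under the basic iridium conditions, or the ee may be low. The fallback sets out from 16 and comes back at 21, replacing hydrogen transfer by an organochromium addition to a preformed aldehyde. Dess–Martin oxidation gives aldehyde 18, used crude. CrCl2-catalysed enantioselective Nozaki–Hiyama allylation with methyl 2-(bromomethyl)acrylate (chiral bis(oxazolinyl)carbazole ligand, Mn, TMSCl) gives methyl (4R,6E,8R)-11-(TBSO)-6-(TBSOCH2)-7-(diethoxymethyl)-8-methyl-2-methylidene-4-(trimethylsilyloxy)undec-6-enoate F6. PPTS in wet acetone, then catalytic TsOH in CH2Cl2, removes the trimethylsilyl group and the acetal and closes the lactone to give 21.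

Step 9. The hindered, conjugated aldehyde may react slowly, allowing reduction or dimerisation of the allylzinc, or the diastereoselectivity may be low. The fallback sets out from 23 and comes back at 25, replacing reductive metalation by allylboration. Pd2(dba)3-catalysed borylation of the allylic bromide with bis(pinacolato)diboron gives (2E)-2-[(2R)-5-(TBSO)pentan-2-yl]-3-(TBSOCH2)-4-[(2R)-5-oxo-4-[(4,4,5,5-tetramethyl-1,3,2-dioxaborolan-2-yl)methyl]-2,5-dihydrofuran-2-yl]but-2-enal F7. Sc(OTf)3-catalysed intramolecular allylboration through the closed chair, then aqueous work-up, gives 25.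

**Further compounds**
F1 | step 3 | (4R)-4,8-dimethylnon-7-en-2-yn-1-ol | OCC#C[C@H](C)CCC=C(C)C
F2 | step 3 | (2Z,4R)-3-(diethoxymethyl)-2-ethenyl-4,8-dimethylnona-2,7-dien-1-ol | C=C/C(CO)=C(/C(OCC)OCC)[C@H](C)CCC=C(C)C
F3 | step 3 | (3Z,5R)-3-(bromomethyl)-4-(diethoxymethyl)-5,9-dimethyldeca-1,3,8-triene | C=C/C(CBr)=C(/C(OCC)OCC)[C@H](C)CCC=C(C)C
F4 | step 3 | [(3E,5R)-4-(diethoxymethyl)-3-ethenyl-5,9-dimethyldeca-3,8-dien-1-yl](isopropoxy)dimethylsilane | C=C/C(CC[Si](C)(C)OC(C)C)=C(/C(OCC)OCC)[C@H](C)CCC=C(C)C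
F5 | step 3 | (3E,5R)-4-(diethoxymethyl)-3-ethenyl-5,9-dimethyldeca-3,8-dien-1-ol | C=C/C(CCO)=C(/C(OCC)OCC)[C@H](C)CCC=C(C)C
F6 | step 6 | methyl (4R,6E,8R)-11-(TBSO)-6-(TBSOCH2)-7-(diethoxymethyl)-8-methyl-2-methylidene-4-(trimethylsilyloxy)undec-6-enoate | CC(C)(C)[Si](C)(C)OC/C(C[C@@H](O[Si](C)(C)C)CC(=C)C(=O)OC)=C(/C(OCC)OCC)[C@H](C)CCCO[Si](C)(C)C(C)(C)C
F7 | step 9 | (2E)-2-[(2R)-5-(TBSO)pentan-2-yl]-3-(TBSOCH2)-4-[(2R)-5-oxo-4-[(4,4,5,5-tetramethyl-1,3,2-dioxaborolan-2-yl)methyl]-2,5-dihydrofuran-2-yl]but-2-enal | CC(C)(C)[Si](C)(C)OC/C(C[C@@H]1C=C(CB2OC(C)(C)C(C)(C)O2)C(=O)O1)=C(/C=O)[C@H](C)CCCO[Si](C)(C)C(C)(C)C
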